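**Assumption:** the SMILES describes the meso (2R,3S) isomer, which is achiral, so there is no enantiomer to select. The route therefore controls only the relative (erythro) configuration. Chiral intermediates are racemic and, where they carry two stereocentres, are drawn as one enantiomer.

**Abbreviation:** Ar = 3,5-dimethoxy-4-(propan-2-yloxy)phenyl (4-isopropoxy-3,5-dimethoxyphenyl).

## Retrosynthetic overview

1. Target 18 ⇐ BCl3 de-isopropylation of 17 ⇐ double deoxygenation (OMs → H) of meso-diol 15.
2. 15 ⇐ LiAlH4 opening of cis-lactone 14 ⇐ face-selective hydrogenation of the E-arylidene lactone 13, which sets the erythro (meso) relationship.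
3. 13 ⇐ intermolecular aldol addition of the lithium enolate of lactone 9 to aldehyde 2, then dehydration; this is the key C–C bond and joins the two aryl halves.
4. 9 ⇐ Stobbe condensation of 2 with dimethyl succinate, C=C hydrogenation, ester reduction and lactonisation; 2 ⇐ syringaldehyde.
5. Ring order: the only ring made is the temporary γ-butyrolactone (step 4), used as the stereochemical template and opened again in step 8.

## Route

Step 1
Reactants: 1 syringaldehyde (4-hydroxy-3,5-dimethoxybenzaldehyde)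
Product: 2 3,5-dimethoxy-4-(propan-2-yloxy)benzaldehyde (ArCHO)
Conditions: 2-bromopropane, K2CO3, DMF, 80 °C
Reagents that add atoms: 2-bromopropane, CC(C)Br
Why: Williamson ether synthesis on the acidic para-formyl phenoxide; the isopropyl ether survives every later base, hydride and hydrogenation and is the one ether BCl3 removes at the end.

Step 2
Reactants: 2 ArCHO; 3 dimethyl succinate
Product: 5 (E)-4-Ar-3-(methoxycarbonyl)but-3-enoic acid, via paraconate lactone 4 (not isolated)
Conditions: NaOMe, MeOH, reflux; then aq. HCl, 0 °C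
Reagents that add atoms: none
Why: Stobbe condensation: aldol addition of the succinate enolate to the non-enolisable aldehyde, lactonisation to 4 and irreversible E1cB ring opening to the carboxylate drive the reaction and give the E half-ester.

Step 3
Reactants: 5 (E)-half-ester
Product: 6 rac-4-Ar-3-(methoxycarbonyl)butanoic acid
Conditions: H2 (1–3 atm), 10% Pd/C, MeOH, rt
Reagents that add atoms: none
Why: Heterogeneous catalytic hydrogenation of the cinnamate-type C=C leaves aryl alkyl ethers, ester and acid untouched; the new stereocentre is racemic, which is harmless for a meso target.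

Step 4
Reactants: 6 rac-4-Ar-3-(methoxycarbonyl)butanoic acid
Product: 9 rac-4-(ArCH2)oxolan-2-one, via potassium carboxylate 7 (not isolated), via hydroxy acid 8 (not isolated)
Conditions: KOH (1 equiv), EtOH, rt; CaCl2, NaBH4, EtOH, −10 °C → rt; then 2 M HCl, rt
Reagents that add atoms: potassium hydroxide, [K+].[OH-] (its potassium is in intermediate 7 only)
Why: Chemoselective borohydride reduction: Ca(BH4)2 reduces the ester but not the carboxylate, and acid-promoted lactonisation then closes the γ-lactone with the arylmethyl group at C4.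

Step 5
Reactants: 9 rac-4-(ArCH2)oxolan-2-one; 2 ArCHO
Product: 11 3-[Ar(hydroxy)methyl]-4-(ArCH2)oxolan-2-one as a diastereomer mixture, via lithium enolate 10 (not isolated)
Conditions: LDA, THF, −78 °C; then 2, −78 °C; AcOH quench
Reagents that add atoms: lithium diisopropylamide, [Li+].CC(C)[N-]C(C)C (its lithium is in intermediate 10 only)
Why: Directed crossed aldol addition of a preformed lactone enolate to a non-enolisable aldehyde forms the bond joining the two aryl halves; the new carbinol and α-centres need no control because steps 6 and 7 erase and reset them.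

Step 6
Reactants: 11 aldol adduct
Product: 13 (E)-3-(Ar-methylidene)-4-(ArCH2)oxolan-2-one (racemic), via benzylic mesylate 12 (not isolated)
Conditions: MsCl, Et3N, CH2Cl2, 0 °C; then DBU, rt
Reagents that add atoms: methanesulfonyl chloride, CS(=O)(=O)Cl (its atoms are in intermediate 12 only)
Why: Mesylation followed by E1cB elimination completes the aldol condensation and gives the conjugated, thermodynamically preferred E-alkene; either alkene isomer would give the same product in step 7.

Step 7
Reactants: 13 (E)-arylidene lactone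
Product: 14 rac-(3S,4R)-3,4-bis(ArCH2)oxolan-2-one (cis)
Conditions: H2 (1–3 atm), 10% Pd/C, EtOAc, rt
Reagents that add atoms: none
Why: Substrate-controlled heterogeneous hydrogenation: H2 adds syn to the exocyclic alkene from the face anti to the C4 arylmethyl group, so the new C3 arylmethyl ends up cis to it, which is the erythro relationship of the meso target.

Step 8
Reactants: 14 cis-lactone
Product: 15 (2R,3S)-2,3-bis(ArCH2)butane-1,4-diol (meso)
Conditions: LiAlH4, THF, −20 → 0 °C (lactone added to the hydride); H2O/NaOH work-up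
Reagents that add atoms: none
Why: LiAlH4 reduction of the lactone to the 1,4-diol is much faster than enolisation at low temperature, so C3 does not epimerise and the cis-lactone gives the meso diol.

Step 9
Reactants: 15 meso-diol
Product: 16 (2R,3S)-2,3-bis(ArCH2)butane-1,4-diyl dimethanesulfonate (meso)
Conditions: MsCl (3 equiv), Et3N (4 equiv), CH2Cl2, −20 → 0 °C
Reagents that add atoms: methanesulfonyl chloride, CS(=O)(=O)Cl
Why: Sulfonylation via sulfene is fast at low temperature, so both hydroxyls are capped before a monomesylate can cyclise to the tetrahydrofuran; no stereocentre is involved.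

Step 10
Reactants: 16 meso-dimesylate
Product: 17 1,1'-[(2R,3S)-2,3-dimethylbutane-1,4-diyl]bis[3,5-dimethoxy-4-(propan-2-yloxy)benzene] (meso)
Conditions: LiEt3BH (6 equiv), THF, 0 °C → reflux
Reagents that add atoms: none
Why: SN2 hydride displacement of the two primary sulfonates (reductive deoxygenation with Super-Hydride) turns both CH2OMs groups into CH3 without touching the stereocentres.

Step 11
Reactants: 17 bis-isopropyl ether
Product: 18 4,4'-[(2R,3S)-2,3-dimethylbutane-1,4-diyl]bis(2,6-dimethoxyphenol) (meso), the target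
Conditions: BCl3 (1 M in CH2Cl2, 4 equiv), CH2Cl2, −78 → 0 °C; H2O work-up
Reagents that add atoms: none
Why: Lewis-acid ether cleavage: BCl3 selectively removes the secondary, sterically twisted isopropyl group flanked by two methoxy groups and leaves the methyl ethers intact at or below 0 °C.

## Compound list

1 | syringaldehyde | COc1cc(C=O)cc(OC)c1O | starting material
2 | 3,5-dimethoxy-4-(propan-2-yloxy)benzaldehyde | COc1cc(C=O)cc(OC)c1OC(C)C | intermediate
3 | dimethyl succinate | COC(=O)CCC(=O)OC | starting material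
4 | methyl 2-Ar-5-oxooxolane-3-carboxylate (paraconate lactone, diastereomer mixture) | COC(=O)C1CC(=O)OC1c1cc(OC)c(OC(C)C)c(OC)c1 | intermediate (not isolated)
5 | (E)-4-Ar-3-(methoxycarbonyl)but-3-enoic acid | COC(=O)/C(CC(=O)O)=C/c1cc(OC)c(OC(C)C)c(OC)c1 | intermediate
6 | rac-4-Ar-3-(methoxycarbonyl)butanoic acid | COC(=O)C(CC(=O)O)Cc1cc(OC)c(OC(C)C)c(OC)c1 | intermediate
7 | potassium rac-4-Ar-3-(methoxycarbonyl)butanoate | COC(=O)C(CC(=O)[O-])Cc1cc(OC)c(OC(C)C)c(OC)c1.[K+] | intermediate (not isolated)
8 | rac-4-Ar-3-(hydroxymethyl)butanoic acid | OCC(CC(=O)O)Cc1cc(OC)c(OC(C)C)c(OC)c1 | intermediate (not isolated)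
9 | rac-4-(ArCH2)oxolan-2-one | O=C1CC(Cc2cc(OC)c(OC(C)C)c(OC)c2)CO1 | intermediate
10 | lithium rac-4-(ArCH2)-4,5-dihydrofuran-2-olate | [Li+].[O-]C1=CC(Cc2cc(OC)c(OC(C)C)c(OC)c2)CO1 | intermediate (not isolated)
11 | 3-[Ar(hydroxy)methyl]-4-(ArCH2)oxolan-2-one (racemic diastereomer mixture) | O=C1OCC(Cc2cc(OC)c(OC(C)C)c(OC)c2)C1C(O)c1cc(OC)c(OC(C)C)c(OC)c1 | intermediate
12 | 3-[Ar(methanesulfonyloxy)methyl]-4-(ArCH2)oxolan-2-one (diastereomer mixture) | O=C1OCC(Cc2cc(OC)c(OC(C)C)c(OC)c2)C1C(OS(C)(=O)=O)c1cc(OC)c(OC(C)C)c(OC)c1 | intermediate (not isolated)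
13 | (E)-3-(Ar-methylidene)-4-(ArCH2)oxolan-2-one (racemic) | O=C1OCC(Cc2cc(OC)c(OC(C)C)c(OC)c2)/C1=C\c1cc(OC)c(OC(C)C)c(OC)c1 | intermediate
14 | rac-(3S,4R)-3,4-bis(ArCH2)oxolan-2-one (cis) | O=C1OC[C@H](Cc2cc(OC)c(OC(C)C)c(OC)c2)[C@@H]1Cc1cc(OC)c(OC(C)C)c(OC)c1 | intermediate
15 | (2R,3S)-2,3-bis(ArCH2)butane-1,4-diol (meso) | CC(C)Oc1c(OC)cc(C[C@@H](CO)[C@@H](CO)Cc2cc(OC)c(OC(C)C)c(OC)c2)cc1OC | intermediate
16 | (2R,3S)-2,3-bis(ArCH2)butane-1,4-diyl dimethanesulfonate (meso) | CC(C)Oc1c(OC)cc(C[C@@H](COS(C)(=O)=O)[C@@H](COS(C)(=O)=O)Cc2cc(OC)c(OC(C)C)c(OC)c2)cc1OC | intermediate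
17 | 1,1'-[(2R,3S)-2,3-dimethylbutane-1,4-diyl]bis[3,5-dimethoxy-4-(propan-2-yloxy)benzene] (meso) | CC(C)Oc1c(OC)cc(C[C@@H](C)[C@@H](C)Cc2cc(OC)c(OC(C)C)c(OC)c2)cc1OC | intermediate
18 | 4,4'-[(2R,3S)-2,3-dimethylbutane-1,4-diyl]bis(2,6-dimethoxyphenol) (meso) | COc1cc(C[C@@H](C)[C@@H](C)Cc2cc(OC)c(O)c(OC)c2)cc(OC)c1O | target

## Step count and risks

Total step count: 11. Longest linear sequence: 11 steps (1 → 18); aldehyde 2 is used twice, in steps 2 and 5.

**Step 7 (face-selective hydrogenation; it sets the meso relationship, and the kinetic cis-lactone can epimerise).** The fallback sets out from 13 and comes back at 14. It replaces surface hydrogenation by conjugate hydride addition and kinetic protonation. L-Selectride in THF at −78 °C adds hydride to the benzylidene carbon of 13 and gives lithium 3,4-bis(ArCH2)-4,5-dihydrofuran-2-olate F1. This enolate is protonated at −78 °C by the bulky donor 2,6-di-tert-butyl-4-methylphenol on the face anti to the C4 arylmethyl group, which delivers the cis-lactone 14. The same enolate can be regenerated with LDA from any batch of 14 of low diastereomeric purity.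

**Step 9 (bis-mesylation of a 1,4-diol; a monomesylate can close to the 3,4-disubstituted tetrahydrofuran).** The fallback sets out from 14 and comes back at 17. It never makes a 1,4-diol, because the two oxygens are removed one after the other. DIBAL-H in toluene at −78 °C reduces 14 to the lactol rac-(3S,4R)-3,4-bis(ArCH2)oxolan-2-ol F2. Ethane-1,2-dithiol with BF3·OEt2 in CH2Cl2 at 0 °C opens it to the hydroxy dithiolane rac-(2R,3S)-4-Ar-2-(ArCH2)-3-(1,3-dithiolan-2-yl)butan-1-ol F3. Raney nickel in refluxing EtOH desulfurises this to rac-(2R,3S)-4-Ar-2-(ArCH2)-3-methylbutan-1-ol F4. Its single hydroxyl is mesylated (MsCl, Et3N) to rac-(2R,3S)-4-Ar-2-(ArCH2)-3-methylbutyl methanesulfonate F5, which cannot cyclise, and LiEt3BH then gives 17.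

**Step 10 (double hydride displacement at β-branched primary mesylates; S–O cleavage would return alcohols).** The fallback sets out from 16 and comes back at 17. It uses sulfur as a temporary bridge. Na2S·9H2O in DMF at 60 °C displaces both mesylates, the second one intramolecularly, and gives (3R,4S)-3,4-bis(ArCH2)thiolane F6 (cis, meso). Raney nickel in refluxing EtOH cleaves both C–S bonds and leaves the two methyl groups of 17.

## Further compounds

F1 | step 7 | lithium 3,4-bis(ArCH2)-4,5-dihydrofuran-2-olate (racemic) | [Li+].[O-]C1=C(Cc2cc(OC)c(OC(C)C)c(OC)c2)C(Cc2cc(OC)c(OC(C)C)c(OC)c2)CO1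
F2 | step 9 | rac-(3S,4R)-3,4-bis(ArCH2)oxolan-2-ol (cis, anomer mixture) | OC1OC[C@H](Cc2cc(OC)c(OC(C)C)c(OC)c2)[C@@H]1Cc1cc(OC)c(OC(C)C)c(OC)c1
F3 | step 9 | rac-(2R,3S)-4-Ar-2-(ArCH2)-3-(1,3-dithiolan-2-yl)butan-1-ol | OC[C@H](Cc1cc(OC)c(OC(C)C)c(OC)c1)[C@@H](C1SCCS1)Cc1cc(OC)c(OC(C)C)c(OC)c1
F4 | step 9 | rac-(2R,3S)-4-Ar-2-(ArCH2)-3-methylbutan-1-ol | OC[C@H](Cc1cc(OC)c(OC(C)C)c(OC)c1)[C@@H](C)Cc1cc(OC)c(OC(C)C)c(OC)c1
F5 | step 9 | rac-(2R,3S)-4-Ar-2-(ArCH2)-3-methylbutyl methanesulfonate | CS(=O)(=O)OC[C@H](Cc1cc(OC)c(OC(C)C)c(OC)c1)[C@@H](C)Cc1cc(OC)c(OC(C)C)c(OC)c1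
F6 | step 10 | (3R,4S)-3,4-bis(ArCH2)thiolane (cis, meso) | C1SC[C@H](Cc2cc(OC)c(OC(C)C)c(OC)c2)[C@@H]1Cc1cc(OC)c(OC(C)C)c(OC)c1
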